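**Retrosynthetic overview**
1. Target ⇐ its phenol MOM ether 36 ⇐ epoxy macrolactone 35: Br and OH are installed at the end by anti SN2 opening of a (7S,8S)-epoxide at C8.
2. The 15-membered lactone (second ring formed) ⇐ seco acid 34 by macrolactonisation at C4–O.
3. C9–C10 ⇐ late union of western sulfone 19 (arene + cyclohexadiene) with eastern epoxy triflate 30 by sulfone alkylation, then desulfonylation.
4. 19 ⇐ aryl boronate 5 (fragment A, from 4-bromophenol) + allylic chloride 17 (fragment B). The cyclohexadiene (first ring formed) is built on (R)-butyrolactone 8 by aldol, ring-closing metathesis and dehydration; a rhodium conjugate addition sets C11.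
5. 30 (fragment C) ⇐ pent-4-ynoic acid via CBS reduction (C4), Negishi carboalumination (E-alkene, C7 methyl, C9) and Sharpless epoxidation (C7, C8).

Convention: locants follow the terpenoid chain of the target — C1(=CH2)/C2/C3(CH3) isopropenyl, C4 ester carbinol, C5, C6, C7 (CH3, OH), C8 (Br), C9, C10, C11 ring CH, C12(CH3)=C13, C14H2, C15(CH3)=C16, C17 benzylic CH2 — so the target is (4S,7S,8R,11S).

**Fragment A (aryl boronate)**

Step 1
Reactants: 1 4-bromophenol
Product: 2 2-(trimethylsilyl)ethyl 4-hydroxybenzoate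
Conditions: CO (1 atm), Me3SiCH2CH2OH (5 equiv), Pd(OAc)2 (2 mol %), Xantphos (4 mol %), Et3N, toluene, 90 °C
Reagents that add atoms: carbon monoxide, [C-]#[O+]; 2-(trimethylsilyl)ethanol, C[Si](C)(C)CCO
Why: Palladium-catalysed alkoxycarbonylation of the aryl bromide (oxidative addition, CO insertion, alcoholysis of the acylpalladium by the excess aliphatic alcohol) installs the para ester directly as a fluoride-labile ester.

Step 2
Reactants: 2 2-(trimethylsilyl)ethyl 4-hydroxybenzoate
Product: 3 2-(trimethylsilyl)ethyl 4-hydroxy-3-iodobenzoate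
Conditions: N-iodosuccinimide (1.05 equiv), TsOH·H2O (10 mol %), MeCN, 0 °C → rt
Reagents that add atoms: N-iodosuccinimide, O=C1CCC(=O)N1I
Why: Electrophilic aromatic iodination goes ortho to the hydroxyl group because para is blocked and the meta-directing ester points to the same carbon.

Step 3
Reactants: 3 2-(trimethylsilyl)ethyl 4-hydroxy-3-iodobenzoate
Product: 4 2-(trimethylsilyl)ethyl 3-iodo-4-(methoxymethoxy)benzoate
Conditions: MOMCl, iPr2NEt, CH2Cl2, 0 °C → rt
Reagents that add atoms: chloromethyl methyl ether, COCCl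
Why: O-alkylation of the phenol with the reactive α-chloro ether gives a MOM acetal that later survives LDA, fluoride, sodium amalgam and the lactonisation.

Step 4
Reactants: 4 2-(trimethylsilyl)ethyl 3-iodo-4-(methoxymethoxy)benzoate
Product: 5 2-(trimethylsilyl)ethyl 4-(methoxymethoxy)-3-(4,4,5,5-tetramethyl-1,3,2-dioxaborolan-2-yl)benzoate
Conditions: B2pin2 (1.2 equiv), PdCl2(dppf) (3 mol %), KOAc (3 equiv), 1,4-dioxane, 85 °C
Reagents that add atoms: bis(pinacolato)diboron, CC1(C)OB(B2OC(C)(C)C(C)(C)O2)OC1(C)C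
Why: Miyaura borylation (oxidative addition of the aryl iodide to zerovalent palladium, acetate-assisted transmetalation with the diboron, reductive elimination) gives the boronate without touching the ester.

**Fragment B (cyclohexadiene) and the western fragment**

Step 5
Reactants: 6 furan-2(5H)-one; 7 potassium trifluoro(prop-1-en-2-yl)borate
Product: 8 (4R)-4-(prop-1-en-2-yl)oxolan-2-one
Conditions: [Rh(cod)2]BF4 (3 mol %), (R)-BINAP (3.3 mol %), toluene/H2O 10:1, 100 °C
Reagents that add atoms: none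
Why: Hayashi–Miyaura rhodium-catalysed asymmetric conjugate addition, in which the alkenylrhodium–BINAP species adds to one enantioface of the butenolide and water protonates the rhodium enolate; (R)-BINAP gives the (R)-lactone by the cyclic-enone facial model, which sets C11.

Step 6
Reactants: 8 (4R)-4-(prop-1-en-2-yl)oxolan-2-one; 9 pent-4-en-2-one
Product: 11 (3R,4R)-3-(2-hydroxypent-4-en-2-yl)-4-(prop-1-en-2-yl)oxolan-2-one, via lithium enolate 10 (not isolated)
Conditions: LiN(iPr)2 (1.1 equiv), THF, −78 °C; then 9 (1.3 equiv), −78 °C; AcOH quench at −78 °C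
Reagents that add atoms: none
Why: Aldol addition of the lactone lithium enolate to the methyl ketone at −78 °C, where C–C bond formation outruns proton transfer; attack anti to the 4-isopropenyl group gives the 3,4-trans lactone, and both this centre and the unselective carbinol centre are erased in step 8.

Step 7
Reactants: 11 (3R,4R)-3-(2-hydroxypent-4-en-2-yl)-4-(prop-1-en-2-yl)oxolan-2-one
Product: 12 (3aR,7aR)-7-hydroxy-4,7-dimethyl-3a,6,7,7a-tetrahydro-2-benzofuran-1(3H)-one
Conditions: second-generation Grubbs catalyst RuCl2(H2IMes)(PCy3)(=CHPh) (5 mol %), CH2Cl2 (5 mM), 40 °C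
Reagents that add atoms: none
Why: Ring-closing metathesis between the isopropenyl and allyl groups, held 1,2 on the lactone, closes the six-membered ring with the trisubstituted C12=C13 alkene and loss of ethene.

Step 8
Reactants: 12 (3aR,7aR)-7-hydroxy-4,7-dimethyl-3a,6,7,7a-tetrahydro-2-benzofuran-1(3H)-one
Product: 14 (3aS)-4,7-dimethyl-3a,6-dihydro-2-benzofuran-1(3H)-one, via tertiary mesylate 13 (not isolated)
Conditions: MsCl (3 equiv), Et3N (8 equiv), DMAP (10 mol %), CH2Cl2, 0 °C → rt
Reagents that add atoms: none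
Why: Mesylation of the tertiary alcohol and E1cB elimination through the lactone enolate put the new tetrasubstituted alkene in conjugation with the carbonyl (C15=C16) and not towards C14 or the methyl group, while C11 is untouched; no stronger base is used, so the skipped diene is not drawn into conjugation.

Step 9
Reactants: 14 (3aS)-4,7-dimethyl-3a,6-dihydro-2-benzofuran-1(3H)-one
Product: 15 [(6S)-6-(hydroxymethyl)-2,5-dimethylcyclohexa-1,4-dien-1-yl]methanol
Conditions: iBu2AlH (4 equiv), CH2Cl2, −78 → 0 °C; aq. potassium sodium tartrate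
Reagents that add atoms: none
Why: Hydride 1,2-reduction of the conjugated lactone (two hydrides at the carbonyl, no conjugate reduction of the tetrasubstituted alkene) gives the allylic/alkyl diol.

Step 10
Reactants: 15 [(6S)-6-(hydroxymethyl)-2,5-dimethylcyclohexa-1,4-dien-1-yl]methanol
Product: 17 [(1S)-6-(chloromethyl)-2,5-dimethylcyclohexa-2,5-dien-1-yl]methyl methanesulfonate, via bis-mesylate 16 (not isolated)
Conditions: MsCl (2.4 equiv), Et3N (3 equiv), CH2Cl2, −40 °C; then LiCl (5 equiv), DMF, −40 → 0 °C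
Reagents that add atoms: methanesulfonyl chloride, CS(=O)(=O)Cl; lithium chloride, [Li+].[Cl-]
Why: Both primary alcohols are sulfonylated through sulfene, and chloride then displaces only the allylic mesylate (SN2 at an allylic carbon at 0 °C) while the β-branched alkyl mesylate is inert, which differentiates the two arms in one flask.

Step 11
Reactants: 17 [(1S)-6-(chloromethyl)-2,5-dimethylcyclohexa-2,5-dien-1-yl]methyl methanesulfonate; 5 2-(trimethylsilyl)ethyl 4-(methoxymethoxy)-3-(4,4,5,5-tetramethyl-1,3,2-dioxaborolan-2-yl)benzoate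
Product: 18 2-(trimethylsilyl)ethyl 3-{[(6S)-6-{[(methanesulfonyl)oxy]methyl}-2,5-dimethylcyclohexa-1,4-dien-1-yl]methyl}-4-(methoxymethoxy)benzoate
Conditions: Pd(PPh3)4 (5 mol %), K3PO4 (2 equiv), THF/H2O 10:1, 50 °C
Reagents that add atoms: none
Why: Suzuki–Miyaura allyl–aryl coupling, in which zerovalent palladium ionises the allylic chloride to a π-allyl complex and reductive elimination at the unhindered primary terminus (C17) keeps the tetrasubstituted ring alkene, the alkyl mesylate being inert to palladium.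

Step 12
Reactants: 18 2-(trimethylsilyl)ethyl 3-{[(6S)-6-{[(methanesulfonyl)oxy]methyl}-2,5-dimethylcyclohexa-1,4-dien-1-yl]methyl}-4-(methoxymethoxy)benzoate
Product: 19 2-(trimethylsilyl)ethyl 3-{[(6S)-6-[(benzenesulfonyl)methyl]-2,5-dimethylcyclohexa-1,4-dien-1-yl]methyl}-4-(methoxymethoxy)benzoate
Conditions: PhSO2Na (2 equiv), Bu4NI (0.2 equiv), DMF, 65 °C
Reagents that add atoms: sodium benzenesulfinate, [Na+].[O-]S(=O)c1ccccc1
Why: SN2 displacement of the primary mesylate (through the iodide formed in situ, Finkelstein catalysis) by the sulfur atom of the ambident sulfinate gives the sulfone that acidifies C10.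

**Fragment C (eastern chain)**

Step 13
Reactants: 20 pent-4-ynoic acid
Product: 21 N-methoxy-N-methylpent-4-ynamide
Conditions: MeNH(OMe)·HCl (1.2 equiv), EDC·HCl (1.2 equiv), Et3N (2.5 equiv), DMAP (5 mol %), CH2Cl2, 0 °C → rt
Reagents that add atoms: N,O-dimethylhydroxylamine hydrochloride, CNOC.Cl
Why: Carbodiimide amide coupling gives the Weinreb amide.

Step 14
Reactants: 21 N-methoxy-N-methylpent-4-ynamide; 22 prop-1-en-2-ylmagnesium bromide
Product: 23 2-methylhept-1-en-6-yn-3-one
Conditions: 22 (2.2 equiv), THF, −20 → 0 °C; cold 1 M HCl quench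
Reagents that add atoms: none
Why: Weinreb ketone synthesis, where the chelated tetrahedral intermediate stops at single addition and collapses to the enone only on the acidic quench; one extra equivalent of the Grignard reagent is consumed by the alkyne C–H.

Step 15
Reactants: 23 2-methylhept-1-en-6-yn-3-one
Product: 24 (3S)-2-methylhept-1-en-6-yn-3-ol
Conditions: (R)-2-methyl-CBS-oxazaborolidine (20 mol %), BH3·SMe2 (0.7 equiv), THF, −30 °C
Reagents that add atoms: none
Why: Corey–Bakshi–Shibata reduction, in which the ketone binds the (R)-oxazaborolidine–borane complex with the larger isopropenyl group away from the B-methyl group, so hydride reaches the face that gives the (S)-allylic alcohol (C4).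

Step 16
Reactants: 24 (3S)-2-methylhept-1-en-6-yn-3-ol
Product: 25 tert-butyl(dimethyl){[(3S)-2-methylhept-1-en-6-yn-3-yl]oxy}silane
Conditions: TBSCl, imidazole, DMF, rt
Reagents that add atoms: tert-butyldimethylsilyl chloride, CC(C)(C)[Si](C)(C)Cl
Why: Imidazole-mediated silylation masks C4–OH against AlMe3, the titanium epoxidation catalyst and LDA.

Step 17
Reactants: 25 tert-butyl(dimethyl){[(3S)-2-methylhept-1-en-6-yn-3-yl]oxy}silane
Product: 28 (2E,6S)-6-{[tert-butyl(dimethyl)silyl]oxy}-3,7-dimethylocta-2,7-dien-1-ol, via alkenylalane 26 (not isolated), via lithium alkenylalanate 27 (not isolated)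
Conditions: AlMe3 (3 equiv), Cp2ZrCl2 (0.3 equiv), CH2Cl2, 0 °C → rt; evaporate; n-BuLi (1.1 equiv), THF, −40 °C; (CH2O)n (5 equiv), rt
Reagents that add atoms: trimethylaluminium, C[Al](C)C; formaldehyde (as paraformaldehyde), C=O
Why: Negishi zirconium-catalysed carboalumination adds CH3 and Al syn across the terminal alkyne with CH3 on the internal carbon, and the alanate then adds to formaldehyde with retention, giving the (E)-trisubstituted allylic alcohol (C7 methyl and C9) in one flask.

Step 18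
Reactants: 28 (2E,6S)-6-{[tert-butyl(dimethyl)silyl]oxy}-3,7-dimethylocta-2,7-dien-1-ol
Product: 29 [(2S,3S)-3-[(3S)-3-{[tert-butyl(dimethyl)silyl]oxy}-4-methylpent-4-en-1-yl]-3-methyloxiran-2-yl]methanol
Conditions: Ti(OiPr)4 (10 mol %), L-(+)-diethyl tartrate (12 mol %), t-BuOOH (2 equiv), 4 Å molecular sieves, CH2Cl2, −20 °C
Reagents that add atoms: tert-butyl hydroperoxide, CC(C)(C)OO
Why: Sharpless asymmetric epoxidation, where the titanium–tartrate complex binds the allylic alcohol and with L-(+)-tartrate delivers oxygen to the face that gives the (2S,3S)-epoxy alcohol (7S,8S in target locants); the isopropenyl alkene has no free allylic OH and is untouched.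

Step 19
Reactants: 29 [(2S,3S)-3-[(3S)-3-{[tert-butyl(dimethyl)silyl]oxy}-4-methylpent-4-en-1-yl]-3-methyloxiran-2-yl]methanol
Product: 30 [(2S,3S)-3-[(3S)-3-{[tert-butyl(dimethyl)silyl]oxy}-4-methylpent-4-en-1-yl]-3-methyloxiran-2-yl]methyl trifluoromethanesulfonate
Conditions: Tf2O (1.1 equiv), 2,6-lutidine (1.5 equiv), CH2Cl2, −78 °C; cold filtration through silica, used at once
Reagents that add atoms: trifluoromethanesulfonic anhydride, O=S(=O)(OS(=O)(=O)C(F)(F)F)C(F)(F)F
Why: O-sulfonylation of the primary alcohol with a hindered pyridine base gives a leaving group reactive enough for carbanion SN2 at −78 °C next to the epoxide.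

**Union and endgame**

Step 20
Reactants: 19 2-(trimethylsilyl)ethyl 3-{[(6S)-6-[(benzenesulfonyl)methyl]-2,5-dimethylcyclohexa-1,4-dien-1-yl]methyl}-4-(methoxymethoxy)benzoate; 30 [(2S,3S)-3-[(3S)-3-{[tert-butyl(dimethyl)silyl]oxy}-4-methylpent-4-en-1-yl]-3-methyloxiran-2-yl]methyl trifluoromethanesulfonate
Product: 32 2-(trimethylsilyl)ethyl 3-{[(6S)-6-{1-(benzenesulfonyl)-2-[(2S,3S)-3-[(3S)-3-{[tert-butyl(dimethyl)silyl]oxy}-4-methylpent-4-en-1-yl]-3-methyloxiran-2-yl]ethyl}-2,5-dimethylcyclohexa-1,4-dien-1-yl]methyl}-4-(methoxymethoxy)benzoate, via lithiated sulfone 31 (not isolated)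
Conditions: LiN(iPr)2 (1.1 equiv), THF/DMPU, −78 °C; then 30 (1.2 equiv), −78 → −50 °C; cold NH4Cl quench
Reagents that add atoms: none
Why: Alkylation of an α-sulfonyl carbanion (the C–C bond-forming half of a Julia-type coupling): LDA removes the most acidic C–H next to the sulfone without attacking the ester, and the soft carbanion displaces the primary triflate by SN2 faster than it opens the trisubstituted epoxide, joining C10 to C9; the new sulfonyl-bearing centre forms as both epimers and is removed in step 21.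

Step 21
Reactants: 32 the coupled sulfone (both C10 epimers)
Product: 33 2-(trimethylsilyl)ethyl 3-{[(6S)-6-{2-[(2S,3S)-3-[(3S)-3-{[tert-butyl(dimethyl)silyl]oxy}-4-methylpent-4-en-1-yl]-3-methyloxiran-2-yl]ethyl}-2,5-dimethylcyclohexa-1,4-dien-1-yl]methyl}-4-(methoxymethoxy)benzoate
Conditions: Na(Hg) (5% Na, 6 equiv), Na2HPO4, MeOH/THF 3:1, −20 °C
Reagents that add atoms: none
Why: Reductive desulfonylation by single-electron transfer from sodium amalgam cleaves the C–S bond and buffered methanol protonates C10, leaving ester, epoxide and skipped diene intact.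

Step 22
Reactants: 33 the desulfonylated silyl ether/silylethyl ester
Product: 34 3-{[(6S)-6-{2-[(2S,3S)-3-[(3S)-3-hydroxy-4-methylpent-4-en-1-yl]-3-methyloxiran-2-yl]ethyl}-2,5-dimethylcyclohexa-1,4-dien-1-yl]methyl}-4-(methoxymethoxy)benzoic acid
Conditions: Bu4NF (4 equiv), THF, 0 °C → rt; pH 7 phosphate buffer; carried on at once as the carboxylate salt
Reagents that add atoms: none
Why: Fluoride-induced desilylation removes the silyl ether and, by β-elimination to ethene and fluorosilane, the 2-(trimethylsilyl)ethyl ester in one operation, without acid that would let C4–OH close onto the epoxide.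

Step 23
Reactants: 34 the seco acid
Product: 35 (4S,7S,8S,11S)-7,8-epoxy macrolactone as its phenol MOM ether
Conditions: 2-methyl-6-nitrobenzoic anhydride (1.3 equiv), DMAP (3 equiv), CH2Cl2 (1 mM, syringe-pump addition over 12 h), rt
Reagents that add atoms: none
Why: Shiina macrolactonisation, in which the mixed anhydride is activated by DMAP and acylated by the only free hydroxyl (C4–OH) under high dilution, closing the 15-membered ring with retention at C4 while the epoxide keeps the future tertiary alcohol masked.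

Step 24
Reactants: 35 the epoxy macrolactone
Product: 36 (4S,7S,8R,11S)-8-bromo-7-hydroxy macrolactone as its phenol MOM ether
Conditions: Li2NiBr4 (0.4 M in THF, 3 equiv), THF, 0 °C → rt; H2O
Reagents that add atoms: dilithium tetrabromonickelate, [Li+].[Li+].[Ni+2].[Br-].[Br-].[Br-].[Br-]
Why: Regioselective SN2 epoxide opening by soft bromide, which attacks the less substituted C8 with inversion (8S to 8R) and leaves the C7–O bond untouched (7S), giving the anti bromohydrin of the target.

Step 25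
Reactants: 36 the MOM-protected bromohydrin
Product: 37 target macrolide CNP0186361.2, (4S,7S,8R,11S)
Conditions: ZnBr2 (1 equiv), n-PrSH (2 equiv), CH2Cl2, 0 °C, 10 min
Reagents that add atoms: none
Why: Lewis-acid-assisted acetal cleavage, where ZnBr2 activates the aryl MOM ether and the thiol captures the methoxymethyl cation within minutes, freeing the phenol without ionising the tertiary alcohol, the allylic ester or the skipped diene.

**Compound list**
1 | 4-bromophenol | Oc1ccc(Br)cc1 | starting material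
2 | 2-(trimethylsilyl)ethyl 4-hydroxybenzoate | C[Si](C)(C)CCOC(=O)c1ccc(O)cc1 | intermediate
3 | 2-(trimethylsilyl)ethyl 4-hydroxy-3-iodobenzoate | C[Si](C)(C)CCOC(=O)c1ccc(O)c(I)c1 | intermediate
4 | 2-(trimethylsilyl)ethyl 3-iodo-4-(methoxymethoxy)benzoate | C[Si](C)(C)CCOC(=O)c1ccc(OCOC)c(I)c1 | intermediate
5 | 2-(trimethylsilyl)ethyl 4-(methoxymethoxy)-3-(4,4,5,5-tetramethyl-1,3,2-dioxaborolan-2-yl)benzoate | C[Si](C)(C)CCOC(=O)c1ccc(OCOC)c(B2OC(C)(C)C(C)(C)O2)c1 | intermediate
6 | furan-2(5H)-one | O=C1C=CCO1 | starting material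
7 | potassium trifluoro(prop-1-en-2-yl)borate | [K+].CC(=C)[B-](F)(F)F | starting material
8 | (4R)-4-(prop-1-en-2-yl)oxolan-2-one | O=C1C[C@H](C(C)=C)CO1 | intermediate
9 | pent-4-en-2-one | CC(=O)CC=C | starting material
10 | lithium enolate of 8 | [Li+].[O-]C1=C[C@H](C(C)=C)CO1 | intermediate
11 | (3R,4R)-3-(2-hydroxypent-4-en-2-yl)-4-(prop-1-en-2-yl)oxolan-2-one (both carbinol epimers) | O=C1[C@@H](C(C)(O)CC=C)[C@H](C(C)=C)CO1 | intermediate
12 | (3aR,7aR)-7-hydroxy-4,7-dimethyl-3a,6,7,7a-tetrahydro-2-benzofuran-1(3H)-one (both C7 epimers) | O=C1[C@H]3C(C)(O)CC=C(C)[C@@H]3CO1 | intermediate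
13 | 7-O-methanesulfonate of 12 | O=C1[C@H]3C(C)(OS(C)(=O)=O)CC=C(C)[C@@H]3CO1 | intermediate
14 | (3aS)-4,7-dimethyl-3a,6-dihydro-2-benzofuran-1(3H)-one | O=C1C3=C(C)CC=C(C)[C@@H]3CO1 | intermediate
15 | [(6S)-6-(hydroxymethyl)-2,5-dimethylcyclohexa-1,4-dien-1-yl]methanol | OCC1=C(C)CC=C(C)[C@@H]1CO | intermediate
16 | bis(methanesulfonate) of 15 | CS(=O)(=O)OCC1=C(C)CC=C(C)[C@@H]1COS(C)(=O)=O | intermediate
17 | [(1S)-6-(chloromethyl)-2,5-dimethylcyclohexa-2,5-dien-1-yl]methyl methanesulfonate | ClCC1=C(C)CC=C(C)[C@@H]1COS(C)(=O)=O | intermediate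
18 | 2-(trimethylsilyl)ethyl 3-{[(6S)-6-{[(methanesulfonyl)oxy]methyl}-2,5-dimethylcyclohexa-1,4-dien-1-yl]methyl}-4-(methoxymethoxy)benzoate | COCOc1ccc(C(=O)OCC[Si](C)(C)C)cc1CC1=C(C)CC=C(C)[C@@H]1COS(C)(=O)=O | intermediate
19 | 2-(trimethylsilyl)ethyl 3-{[(6S)-6-[(benzenesulfonyl)methyl]-2,5-dimethylcyclohexa-1,4-dien-1-yl]methyl}-4-(methoxymethoxy)benzoate | COCOc1ccc(C(=O)OCC[Si](C)(C)C)cc1CC1=C(C)CC=C(C)[C@@H]1CS(=O)(=O)c1ccccc1 | intermediate
20 | pent-4-ynoic acid | C#CCCC(=O)O | starting material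
21 | N-methoxy-N-methylpent-4-ynamide | C#CCCC(=O)N(C)OC | intermediate
22 | prop-1-en-2-ylmagnesium bromide | CC(=C)[Mg]Br | starting material
23 | 2-methylhept-1-en-6-yn-3-one | C=C(C)C(=O)CCC#C | intermediate
24 | (3S)-2-methylhept-1-en-6-yn-3-ol | C=C(C)[C@@H](O)CCC#C | intermediate
25 | tert-butyl(dimethyl){[(3S)-2-methylhept-1-en-6-yn-3-yl]oxy}silane | C=C(C)[C@@H](O[Si](C)(C)C(C)(C)C)CCC#C | intermediate
26 | dimethyl[(1E,5S)-5-{[tert-butyl(dimethyl)silyl]oxy}-2,6-dimethylhepta-1,6-dien-1-yl]alumane | C=C(C)[C@@H](O[Si](C)(C)C(C)(C)C)CC/C(C)=C/[Al](C)C | intermediate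
27 | lithium butyl(dimethyl)alkenylaluminate from 26 | [Li+].C=C(C)[C@@H](O[Si](C)(C)C(C)(C)C)CC/C(C)=C/[Al-](C)(C)CCCC | intermediate
28 | (2E,6S)-6-{[tert-butyl(dimethyl)silyl]oxy}-3,7-dimethylocta-2,7-dien-1-ol | C=C(C)[C@@H](O[Si](C)(C)C(C)(C)C)CC/C(C)=C/CO | intermediate
29 | [(2S,3S)-3-[(3S)-3-{[tert-butyl(dimethyl)silyl]oxy}-4-methylpent-4-en-1-yl]-3-methyloxiran-2-yl]methanol | C=C(C)[C@@H](O[Si](C)(C)C(C)(C)C)CC[C@]1(C)O[C@H]1CO | intermediate
30 | trifluoromethanesulfonate of 29 | C=C(C)[C@@H](O[Si](C)(C)C(C)(C)C)CC[C@]1(C)O[C@H]1COS(=O)(=O)C(F)(F)F | intermediate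
31 | C10-lithiated sulfone 19 | [Li+].COCOc1ccc(C(=O)OCC[Si](C)(C)C)cc1CC1=C(C)CC=C(C)[C@@H]1[CH-]S(=O)(=O)c1ccccc1 | intermediate
32 | coupled sulfone: silylethyl ester, C4-O-TBS, (7S,8S)-epoxide, C10-SO2Ph (both C10 epimers), phenol MOM ether | C=C(C)[C@@H](O[Si](C)(C)C(C)(C)C)CC[C@]1(C)O[C@H]1CC(S(=O)(=O)c1ccccc1)[C@H]2C(C)=CCC(C)=C2Cc2cc(C(=O)OCC[Si](C)(C)C)ccc2OCOC | intermediate
33 | desulfonylated coupling product: silylethyl ester, C4-O-TBS, (7S,8S)-epoxide, phenol MOM ether | C=C(C)[C@@H](O[Si](C)(C)C(C)(C)C)CC[C@]1(C)O[C@H]1CC[C@H]2C(C)=CCC(C)=C2Cc2cc(C(=O)OCC[Si](C)(C)C)ccc2OCOC | intermediate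
34 | seco acid: (4S)-hydroxy, (7S,8S)-epoxide, (11S), phenol MOM ether | C=C(C)[C@@H](O)CC[C@]1(C)O[C@H]1CC[C@H]2C(C)=CCC(C)=C2Cc2cc(C(=O)O)ccc2OCOC | intermediate
35 | (4S,7S,8S,11S)-7,8-epoxy macrolactone, phenol MOM ether | C=C(C)[C@@H]1CC[C@]3(C)O[C@H]3CC[C@H]2C(C)=CCC(C)=C2Cc2cc(ccc2OCOC)C(=O)O1 | intermediate
36 | (4S,7S,8R,11S)-8-bromo-7-hydroxy macrolactone, phenol MOM ether | C=C(C)[C@@H]1CC[C@](C)(O)[C@H](Br)CC[C@H]2C(C)=CCC(C)=C2Cc2cc(ccc2OCOC)C(=O)O1 | intermediate
37 | target CNP0186361.2, (4S,7S,8R,11S) | C=C(C)[C@@H]1CC[C@](C)(O)[C@H](Br)CC[C@H]2C(C)=CCC(C)=C2Cc2cc(ccc2O)C(=O)O1 | target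

**Step count and risks**

Total step count: 25. Longest linear sequence: 14 steps (steps 5–12, then 20–25); the chain branch is 13 steps and the aryl branch 12.

Step 11 (allyl–aryl Suzuki coupling). The π-allylpalladium from 17 sits next to the doubly allylic C14H2, so β-hydride loss to a methylenecyclohexadiene and then an arene can compete, as can attack at the hindered terminus. The fallback sets out from 17 and phenol 2 and returns at 18, and makes the aryl–C17 bond without palladium by phenoxide C-alkylation. The sodium salt of 2 (NaH, toluene) is stirred with 17 at rt; in the non-polar medium the tight ion pair alkylates at the ortho carbon, giving 2-(trimethylsilyl)ethyl 4-hydroxy-3-{[(6S)-6-{[(methanesulfonyl)oxy]methyl}-2,5-dimethylcyclohexa-1,4-dien-1-yl]methyl}benzoate F1, and MOMCl/iPr2NEt then gives 18. This route needs none of 3, 4 or 5.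

Step 23 (macrolactonisation). The ring is a 15-membered meta-bridged lactone closed at a hindered allylic alcohol, and the hydroxy-epoxy acid 34 is itself prone to acid-induced closure of C4–OH onto the epoxide. The fallback sets out from 19 and 29 and returns at 35; it forms the ester bond first, between two fragments, and closes the ring by C–C bond formation. Bu4NF converts 19 into 3-{[(6S)-6-[(benzenesulfonyl)methyl]-2,5-dimethylcyclohexa-1,4-dien-1-yl]methyl}-4-(methoxymethoxy)benzoic acid F2 and 29 into (3S)-1-[(2S,3S)-3-(hydroxymethyl)-2-methyloxiran-2-yl]-4-methylpent-4-en-3-ol F3. I2/PPh3/imidazole at 0 °C iodinates only the primary alcohol, giving (3S)-1-[(2S,3R)-3-(iodomethyl)-2-methyloxiran-2-yl]-4-methylpent-4-en-3-ol F4 (same geometry; the descriptor changes by priority). EDC/DMAP joins F2 and F4 to the hydroxy-ester-linked sulfone iodide F5. LiN(iPr)2 in THF/DMPU at 1 mM and −78 °C then closes the ring by intramolecular sulfone alkylation to the macrocyclic C10 sulfone F6 (both C10 epimers), and buffered Na(Hg) removes the sulfonyl group to give 35. Steps 19–23 are bypassed.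

Step 24 (bromide opening). If bromide attacks the tertiary C7 instead of C8, the wrong regioisomer forms. The fallback sets out from 35 and returns at 36, and turns that regioisomer into the same product by a bromonium relay. MgBr2·OEt2 (Et2O, −20 °C) opens the epoxide at C7 with inversion, giving the (4S,7R,8S,11S)-7-bromo-8-hydroxy macrolactone MOM ether F7. Tf2O with 2,6-di-tert-butyl-4-methylpyridine at −78 °C gives its 8-O-triflate F8, which is not isolated. On adding aqueous THF the tertiary bromine displaces the triflate anti to form the bromonium ion, and water opens it at the tertiary C7 with inversion. Oxygen is then on the original epoxide face at C7 and bromine on the opposite face at C8, which is 36.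

Further compounds
F1 | step 11 | 2-(trimethylsilyl)ethyl 4-hydroxy-3-{[(6S)-6-{[(methanesulfonyl)oxy]methyl}-2,5-dimethylcyclohexa-1,4-dien-1-yl]methyl}benzoate | C[Si](C)(C)CCOC(=O)c1ccc(O)c(CC2=C(C)CC=C(C)[C@@H]2COS(C)(=O)=O)c1
F2 | step 23 | 3-{[(6S)-6-[(benzenesulfonyl)methyl]-2,5-dimethylcyclohexa-1,4-dien-1-yl]methyl}-4-(methoxymethoxy)benzoic acid | COCOc1ccc(C(=O)O)cc1CC1=C(C)CC=C(C)[C@@H]1CS(=O)(=O)c1ccccc1
F3 | step 23 | (3S)-1-[(2S,3S)-3-(hydroxymethyl)-2-methyloxiran-2-yl]-4-methylpent-4-en-3-ol | C=C(C)[C@@H](O)CC[C@]1(C)O[C@H]1CO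
F4 | step 23 | (3S)-1-[(2S,3R)-3-(iodomethyl)-2-methyloxiran-2-yl]-4-methylpent-4-en-3-ol | C=C(C)[C@@H](O)CC[C@]1(C)O[C@H]1CI
F5 | step 23 | (3S)-1-[(2S,3R)-3-(iodomethyl)-2-methyloxiran-2-yl]-4-methylpent-4-en-3-yl 3-{[(6S)-6-[(benzenesulfonyl)methyl]-2,5-dimethylcyclohexa-1,4-dien-1-yl]methyl}-4-(methoxymethoxy)benzoate | C=C(C)[C@@H](OC(=O)c2ccc(OCOC)c(CC3=C(C)CC=C(C)[C@@H]3CS(=O)(=O)c3ccccc3)c2)CC[C@]1(C)O[C@H]1CI
F6 | step 23 | C10-(benzenesulfonyl) derivative of epoxy macrolactone 35 (both C10 epimers) | C=C(C)[C@@H]1CC[C@]3(C)O[C@H]3CC(S(=O)(=O)c3ccccc3)[C@H]2C(C)=CCC(C)=C2Cc2cc(ccc2OCOC)C(=O)O1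
F7 | step 24 | (4S,7R,8S,11S)-7-bromo-8-hydroxy macrolactone, phenol MOM ether | C=C(C)[C@@H]1CC[C@@](C)(Br)[C@@H](O)CC[C@H]2C(C)=CCC(C)=C2Cc2cc(ccc2OCOC)C(=O)O1
F8 | step 24 | 8-O-trifluoromethanesulfonate of F7 | C=C(C)[C@@H]1CC[C@@](C)(Br)[C@@H](OS(=O)(=O)C(F)(F)F)CC[C@H]2C(C)=CCC(C)=C2Cc2cc(ccc2OCOC)C(=O)O1
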